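Readings and results were computed for an exercise.

With 2 equiv of coupling partner the spring run holds more target than the dawn run with 1 equiv, 58.6% against 39.0% at 2.50 min, yet target falls with time in both runs.

in all of them: substrate 0.20 M
- dawn: coupling partner 1 equiv; the very flask that is asked about, followed so far
- spring: coupling partner 2 equiv; run made earlier
- flask: coupling partner 1.00 equiv; time 12 min

| run | time / min | target / % | substrate / % |
|---|---|---|---|
| dawn | 0.833 | 46.7 | 8.9 |
| dawn | 2.50 | 39.0 | 6.9 |
| dawn | 4.00 | 33.8 | 4.9 |
| dawn | 6.00 | 31.1 | 4.9 |
| dawn | 10.0 | 26.8 | 4.0 |
| spring | 0.200 | 69.4 | 4.8 |
| spring | 0.417 | 68.4 | 4.3 |
| spring | 0.667 | 66.4 | 4.2 |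
| spring | 1.33 | 62.6 | 4.8 |
| spring | 2.50 | 58.6 | 4.0 |

(scatter of a reading: 0.5 percentage points)

- north-east: at 12 min take out 90% of the target then present, then wait 12 min
- south-east: at 12 min add substrate, 50.0% of the amount charged, then wait 12 min
- west: at 12 min add coupling partner, 100% of the amount charged, then wait 12 min
- south-west: change nothing and wait 12 min more

- target taken out counts as made
- the analysis behind the earlier runs scatters by 0.5 percentage points, standard deviation
- additions bring no volume worth counting
- a reading of substrate is of its free form alone

* target, in percent of the substrate first charged, at 12 min
* what to do for the largest gain in target; "none" if nothing gains more than 2 percentage points (north-east / south-east / west / south-west / none)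
* target present, with what was taken out counted in, in percent of the substrate first charged, after south-east
* target present, with what was taken out counted in, in percent of the substrate first charged, after south-west

**What do you reckon with?** With what is left, each as a share of the substrate charged: T is target, S free substrate, and L coupling partner left, taken as its charge less T.

**Why should more partner hold more target?** If target stands in balance with the other two, one quotient stays put. The last dawn reading gives 9.15 and the last spring reading 10.4. This is the holding number H = T/(S·L), an apparent equilibrium constant.

**But substrate reads 4.0% with a scatter of 0.5 percentage points. Do those two agree?** As closely as that scatter can tell.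

**Then why does target fall?** In the last dawn reading, 69.2% of the substrate is neither target nor free substrate. So something drains free substrate, and with H held, target goes down with it.

**Target in the flask at 12 min?** The line through the last two dawn readings reaches 24.7%. The fall is slowing, so I say slightly above that. H then asks for S near 3.57%.

**And if target is taken out?** 22.2% is banked. The remainder shares out again by H·L and rebuilds 5.27% of target, so my estimate of the total is 27.5%.

The forecast says 25% now, north-east as the best move, 26% after south-east and 18% after south-west: “North-east narrowly beats south-east, but this is close”.

    substrate + coupling partner ⇌ target (K = 60.0 M⁻¹, k = 1.60 M⁻¹ s⁻¹)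
    2 substrate → self-condensation product (k = 0.447 M⁻¹ s⁻¹)
    substrate + coupling partner ⇌ isomer of the product (K = 22.0 M⁻¹, k = 0.244 M⁻¹ s⁻¹)

The flask gives 25.6%, and north-east is best, gaining 6.5 points on what the flask holds at 12 min, while south-east ends at 25.8% and south-west at 19.7%. H comes to 10.6 in this flask at 12.0 min, and to 10.1 in the neighbour read at 5.00 min, which holds 32.8% of target. So target in this flask is a store that pays out as substrate is drained. The main reason for the loss is the falling back of target to substrate and coupling partner: with that way back removed, the same flask stands at 75.1% instead of 25.6%.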